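Target ⇐ hydrogenolysis of one benzyl ether ⇐ LiAlH4 opening of a cis-fused aryl furo[3,4-c]furanone; this lactone is a temporary ring that ties the C3 hydroxymethyl carbon (at the acid level) to the benzylic oxygen of the C4 side chain.
Bicyclic lactone ⇐ acyclic MOM ether/MOM ester in one Lewis-acid cascade: acetal ionisation, closure of the oxolane by its C4–C5 bond (styrene carbon onto O=CH2+), then closure of the lactone at the benzylic cation; the oxolane forms first, the lactone second, in the same flask.
Enabling feature: oxolane C5 is a CH2 between O1 and C4, i.e. a formaldehyde carbon; the C4 substituent is a carbinol carbon para to an aryl ether oxygen, i.e. the hydration site of a stabilised benzylic cation; that carbinol oxygen and the C3 carbon are cis and 1,4-related, so an acid-level C3 carbon can catch the cation.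
Cascade precursor ⇐ Evans syn aldol of an (E)-4-aryl-but-3-enoyl oxazolidinone with a vanillin carbamate (sets oxolane C2 and C3); the C2 aryl ring is made electron-poor (carbamate), the styrene ring is kept electron-rich (benzyl ether).
Butenoic acid ⇐ Wittig reaction of O-benzylvanillin; both aryl rings come from vanillin.

Key step: step 7

Remark: the target is taken as drawn, (7S,8R,7'S,8'R), i.e. 2,3-trans-3,4-cis on the oxolane; lignan locants are used in the text (oxolane C2 = C7, C3 = C8, C4 = C8', C5 = C9'; C9 = hydroxymethyl carbon on C8, C7' = carbinol carbon on C8').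

Step 1
Reactants: 1 4-(benzyloxy)-3-methoxybenzaldehyde; 2 (2-carboxyethyl)triphenylphosphonium bromide
Product: 4 (3E)-4-[4-(benzyloxy)-3-methoxyphenyl]but-3-enoic acid, via carboxylate ylide 3 (not isolated)
Conditions: 2, NaN(SiMe3)2 (2 equiv per 2), THF, 0 °C; 1, −78 °C → rt; aq. HCl; crystallisation
Reagents that add atoms: none
Why: Wittig olefination: the ylide 3, made with two equivalents of base, condenses with the aryl aldehyde, and carboxylate-bearing ylides of this kind are expected to give mainly the E alkene, the double bond staying in conjugation with the ring; crystallisation of the acid should remove any Z isomer.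

Step 2
Reactants: 4 (3E)-4-[4-(benzyloxy)-3-methoxyphenyl]but-3-enoic acid; 5 (4S)-4-benzyl-1,3-oxazolidin-2-one
Product: 7 (4S)-4-benzyl-3-{(3E)-4-[4-(benzyloxy)-3-methoxyphenyl]but-3-enoyl}-1,3-oxazolidin-2-one, via mixed pivalic anhydride 6 (not isolated)
Conditions: PivCl, Et3N, THF, −20 °C; then 5, LiCl, −20 °C → rt
Reagents that add atoms: none
Why: N-acylation of the oxazolidinone through the mixed pivalic anhydride 6 (LiCl/Et3N variant), which needs no strong base and so should leave the β,γ-double bond in place.

Step 3
Reactants: 8 vanillin (4-hydroxy-3-methoxybenzaldehyde)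
Product: 9 4-formyl-2-methoxyphenyl dimethylcarbamate
Conditions: Me2NCOCl, K2CO3, MeCN, 60 °C
Reagents that add atoms: dimethylcarbamoyl chloride, CN(C)C(=O)Cl
Why: O-carbamoylation of the phenol (acyl substitution); the carbamate makes this ring electron-poor, so that the benzylic C–O bond later attached to it does not ionise in step 7, and it is stable to LiOOH yet cleaved by LiAlH4.

Step 4
Reactants: 7 (4S)-4-benzyl-3-{(3E)-4-[4-(benzyloxy)-3-methoxyphenyl]but-3-enoyl}-1,3-oxazolidin-2-one; 9 4-formyl-2-methoxyphenyl dimethylcarbamate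
Product: 11 (4S)-4-benzyl-3-[(2S,3E)-4-[4-(benzyloxy)-3-methoxyphenyl]-2-{(S)-[4-(dimethylcarbamoyloxy)-3-methoxyphenyl](hydroxy)methyl}but-3-enoyl]-1,3-oxazolidin-2-one, via boron dienolate 10 (not isolated)
Conditions: Bu2BOTf, Et3N, CH2Cl2, −78 → 0 °C; 9, −78 → 0 °C; pH 7 buffer (NaH2PO4/Na2HPO4), MeOH, 30% H2O2, 0 °C
Reagents that add atoms: none
Why: Evans syn aldol reaction: the (Z)-boron dienolate 10 reacts at its α-carbon through a closed chair (Zimmerman–Traxler) transition state on the face opposite the benzyl group of the (S)-auxiliary, which sets the carbinol centre (S) and the α-centre (S) in a syn relation, the E double bond being carried through.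

Step 5
Reactants: 11 the aldol adduct of step 4
Product: 13 (2S,3E)-4-[4-(benzyloxy)-3-methoxyphenyl]-2-{(S)-[4-(dimethylcarbamoyloxy)-3-methoxyphenyl](hydroxy)methyl}but-3-enoic acid, via peroxy acid 12 (not isolated)
Conditions: LiOH·H2O, 30% H2O2, THF/H2O, 0 °C; Na2SO3; HCl to pH 3
Reagents that add atoms: lithium hydroperoxide, [Li+].[O-]O (from LiOH and H2O2)
Why: Hydroperoxide cleavage of the imide: LiOOH attacks the exocyclic carbonyl group, sulfite reduces the peroxy acid 12, and at 0 °C the aryl carbamate, the benzyl ether and the α-stereocentre are expected to be untouched.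

Step 6
Reactants: 13 the hydroxy acid of step 5
Product: 14 methoxymethyl (2S,3E)-4-[4-(benzyloxy)-3-methoxyphenyl]-2-{(S)-[4-(dimethylcarbamoyloxy)-3-methoxyphenyl](methoxymethoxy)methyl}but-3-enoate
Conditions: MOMCl (3 equiv), iPr2NEt (4 equiv), CH2Cl2, 0 °C → rt
Reagents that add atoms: chloromethyl methyl ether, COCCl
Why: Double O-alkylation (carboxylate and hindered secondary alcohol) with MOMCl and iPr2NEt; the MOM ether is the latent O=CH2+ unit and the MOM ester is a carboxyl group that can shed its alkyl group as a stabilised cation, and no stereocentre is touched.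

Step 7
Reactants: 14 the MOM ether/MOM ester of step 6
Product: 17 (3S,3aR,6S,6aS)-3-[4-(benzyloxy)-3-methoxyphenyl]-6-[4-(dimethylcarbamoyloxy)-3-methoxyphenyl]tetrahydro-1H,3H-furo[3,4-c]furan-1-one, via oxocarbenium triflate 15 (not isolated), via benzylic cation triflate 16 (not isolated)
Conditions: TMSOTf (0.5 equiv), 2,6-di-tert-butyl-4-methylpyridine (0.2 equiv), CH2Cl2 (0.02 M), −78 → −30 °C; Et3N quench
Reagents that add atoms: none
Why: Proposed new method: TMSOTf takes methoxide from the MOM ether (the less hindered acetal oxygen) and gives the O-methylene oxocarbenium ion 15; the non-benzylic carbon of the electron-rich E-styrene attacks its CH2 carbon (5-exo-trig with respect to the alkene, the oxygen and the CH2 of the former acetal becoming O1 and C5 of the oxolane) and forms the C4–C5 bond and the 4-benzyloxy-stabilised benzylic cation 16, which is caught by the carbonyl oxygen of the MOM ester (five-membered O-closure onto the trigonal cation, a γ-lactonisation) with loss of MeOCH2+, which combines with TMSOMe to dimethoxymethane and returns TMSOTf. The closest known reaction types are the oxonium-Prins cyclisation of styrenyl homoallylic acetals to 3-(α-substituted benzyl)oxolanes and the capture of benzylic cations by a neighbouring carboxyl oxygen as in halolactonisation; their union, with formaldehyde as the acetal carbon and a carboxyl group as terminator, is not known. The ring-fusion centre C8' is set by the allylic centre C8: the oxocarbenium carbon is held on the face of the tether, and the acyl group is expected to lie in the plane of the alkene (acceptor away from the π system, its oxygen next to the developing cation), which gives the cis arrangement; a cation of the other configuration cannot reach the carboxyl group, so the bicycle that is isolated can only be cis-fused. The benzylic centre C7' is set by the E geometry of the alkene through anti addition of carbon and oxygen with least motion of the cation, which puts the aryl group on the convex face, also the more stable position. The step needs ionisation at the acetal carbon and not at the benzylic C7–O bond, which the electron-poor carbamate ring secures, and attack through the non-benzylic alkene carbon (oxolane and not a six-membered ring or an oxonia-Cope shift), which the 4-benzyloxy group secures by polarising the styrene; the hindered pyridine and the low temperature keep protic acid from re-ionising the benzylic lactone.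

Step 8
Reactants: 17 the bicyclic lactone of step 7
Product: 18 4-[(2S,3R,4R)-4-{(S)-[4-(benzyloxy)-3-methoxyphenyl](hydroxy)methyl}-3-(hydroxymethyl)oxolan-2-yl]-2-methoxyphenol
Conditions: LiAlH4 (excess), THF, 0 °C → 40 °C; aq. KNaC4H4O6 (potassium sodium tartrate) work-up
Reagents that add atoms: none
Why: Hydride reduction: LiAlH4 opens the γ-lactone to the primary alcohol and the benzylic alkoxide without breaking the C–O bond at the benzylic centre, so its configuration is kept, and the same reagent reduces the aryl carbamate to the phenoxide and trimethylamine.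

Step 9
Reactants: 18 the O-benzyl ether of step 8
Product: 19 4-[(2S,3R,4R)-4-{(S)-hydroxy(4-hydroxy-3-methoxyphenyl)methyl}-3-(hydroxymethyl)oxolan-2-yl]-2-methoxyphenol
Conditions: H2 (1 atm), 10% Pd/C, EtOAc, rt, stopped when 18 is consumed
Reagents that add atoms: none
Why: Catalytic hydrogenolysis of the benzyl aryl ether, which under neutral conditions is expected to be much faster than cleavage of the benzylic alcohol or of the benzylic ring C–O bond; no stereocentre is touched.

Compound list
1 | 4-(benzyloxy)-3-methoxybenzaldehyde (O-benzylvanillin) | O=Cc1ccc(OCc2ccccc2)c(OC)c1 | starting material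
2 | (2-carboxyethyl)triphenylphosphonium bromide | OC(=O)CC[P+](c1ccccc1)(c1ccccc1)c1ccccc1.[Br-] | starting material
3 | sodium 3-(triphenylphosphoranylidene)propanoate, the carboxylate ylide (formed in the flask, step 1) | [Na+].[O-]C(=O)C[CH-][P+](c1ccccc1)(c1ccccc1)c1ccccc1 | intermediate
4 | (3E)-4-[4-(benzyloxy)-3-methoxyphenyl]but-3-enoic acid | OC(=O)C/C=C/c1ccc(OCc2ccccc2)c(OC)c1 | intermediate
5 | (4S)-4-benzyl-1,3-oxazolidin-2-one | O=C1N[C@@H](Cc2ccccc2)CO1 | starting material
6 | mixed anhydride of 4 with pivalic acid (formed in the flask, step 2) | CC(C)(C)C(=O)OC(=O)C/C=C/c1ccc(OCc2ccccc2)c(OC)c1 | intermediate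
7 | (4S)-4-benzyl-3-{(3E)-4-[4-(benzyloxy)-3-methoxyphenyl]but-3-enoyl}-1,3-oxazolidin-2-one | O=C(C/C=C/c1ccc(OCc2ccccc2)c(OC)c1)N1[C@@H](Cc2ccccc2)COC1=O | intermediate
8 | vanillin (4-hydroxy-3-methoxybenzaldehyde) | O=Cc1ccc(O)c(OC)c1 | starting material
9 | 4-formyl-2-methoxyphenyl dimethylcarbamate | O=Cc1ccc(OC(=O)N(C)C)c(OC)c1 | intermediate
10 | (Z)-dibutylboron dienolate of 7 (formed in the flask, step 4) | CCCCB(CCCC)O/C(=C\C=C\c1ccc(OCc2ccccc2)c(OC)c1)N1[C@@H](Cc2ccccc2)COC1=O | intermediate
11 | (4S)-4-benzyl-3-[(2S,3E)-4-[4-(benzyloxy)-3-methoxyphenyl]-2-{(S)-[4-(dimethylcarbamoyloxy)-3-methoxyphenyl](hydroxy)methyl}but-3-enoyl]-1,3-oxazolidin-2-one | O[C@H](c1ccc(OC(=O)N(C)C)c(OC)c1)[C@H](/C=C/c1ccc(OCc2ccccc2)c(OC)c1)C(=O)N1[C@@H](Cc2ccccc2)COC1=O | intermediate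
12 | peroxy acid corresponding to 13 (formed in the flask, step 5) | O[C@H](c1ccc(OC(=O)N(C)C)c(OC)c1)[C@H](/C=C/c1ccc(OCc2ccccc2)c(OC)c1)C(=O)OO | intermediate
13 | (2S,3E)-4-[4-(benzyloxy)-3-methoxyphenyl]-2-{(S)-[4-(dimethylcarbamoyloxy)-3-methoxyphenyl](hydroxy)methyl}but-3-enoic acid | O[C@H](c1ccc(OC(=O)N(C)C)c(OC)c1)[C@H](/C=C/c1ccc(OCc2ccccc2)c(OC)c1)C(=O)O | intermediate
14 | methoxymethyl (2S,3E)-4-[4-(benzyloxy)-3-methoxyphenyl]-2-{(S)-[4-(dimethylcarbamoyloxy)-3-methoxyphenyl](methoxymethoxy)methyl}but-3-enoate | COCO[C@H](c1ccc(OC(=O)N(C)C)c(OC)c1)[C@H](/C=C/c1ccc(OCc2ccccc2)c(OC)c1)C(=O)OCOC | intermediate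
15 | O-methylene oxocarbenium triflate derived from 14 (formed in the flask, step 7) | C=[O+][C@H](c1ccc(OC(=O)N(C)C)c(OC)c1)[C@H](/C=C/c1ccc(OCc2ccccc2)c(OC)c1)C(=O)OCOC.[O-]S(=O)(=O)C(F)(F)F | intermediate
16 | benzylic cation triflate with the oxolane closed (formed in the flask, step 7) | COc1cc([CH+][C@H]2CO[C@H](c3ccc(OC(=O)N(C)C)c(OC)c3)[C@H]2C(=O)OCOC)ccc1OCc1ccccc1.[O-]S(=O)(=O)C(F)(F)F | intermediate
17 | (3S,3aR,6S,6aS)-3-[4-(benzyloxy)-3-methoxyphenyl]-6-[4-(dimethylcarbamoyloxy)-3-methoxyphenyl]tetrahydro-1H,3H-furo[3,4-c]furan-1-one | COc1cc([C@@H]3[C@H]2CO[C@H](c4ccc(OC(=O)N(C)C)c(OC)c4)[C@H]2C(=O)O3)ccc1OCc1ccccc1 | intermediate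
18 | 4-[(2S,3R,4R)-4-{(S)-[4-(benzyloxy)-3-methoxyphenyl](hydroxy)methyl}-3-(hydroxymethyl)oxolan-2-yl]-2-methoxyphenol | COc1cc([C@@H](O)[C@H]2CO[C@H](c3ccc(O)c(OC)c3)[C@H]2CO)ccc1OCc1ccccc1 | intermediate
19 | 4-[(2S,3R,4R)-4-{(S)-hydroxy(4-hydroxy-3-methoxyphenyl)methyl}-3-(hydroxymethyl)oxolan-2-yl]-2-methoxyphenol | COc1cc([C@@H](O)[C@H]2CO[C@H](c3ccc(O)c(OC)c3)[C@H]2CO)ccc1O | target

Total step count: 9. Longest linear sequence: 8 steps (1 → 4 → 7 → 11 → 13 → 14 → 17 → 18 → 19).

Steps most likely to fail

First, step 7 (the key step). What may go wrong: attack of the oxocarbenium ion on the other face of the alkene, after which the cation cannot be captured by the carboxyl group and drains away by proton loss or oligomerisation; slow capture would have the same effect. The fallback uses known reactions and is convergent in the ring-fusion centre; it sets out from 14 and returns at 17. Ionisation of 14 with TMSOTf (1.1 equiv) and an excess of 2,6-di-tert-butyl-4-methylpyridine at −40 → 0 °C lets the benzylic cation end by loss of the ring proton next to it (Prins cyclisation with elimination). From either face of attack this should give the same benzylidene oxolane, methoxymethyl (2S,3S,4Z)-4-[4-(benzyloxy)-3-methoxybenzylidene]-2-[4-(dimethylcarbamoyloxy)-3-methoxyphenyl]oxolane-3-carboxylate F1; any 17 formed directly is collected. Hydroboration–oxidation of F1 (BH3·SMe2, THF, 0 °C; then NaOH, H2O2, which also hydrolyses the MOM ester) adds H and OH syn to the Z alkene from the face opposite the C3 carboxyl group. After acidification it should give (2S,3S,4R)-4-{(S)-[4-(benzyloxy)-3-methoxyphenyl](hydroxy)methyl}-2-[4-(dimethylcarbamoyloxy)-3-methoxyphenyl]oxolane-3-carboxylic acid F2, whose cis γ-hydroxy acid closes to 17 with PPTS in CH2Cl2. Here the two new centres come from a substrate-controlled syn hydroboration and no longer from the cationic capture.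

Second, step 4. What may go wrong: reaction of the boron dienolate through its γ-carbon, or migration of the double bond into conjugation with the imide during enolisation, with loss of regio- and diastereocontrol. In the fallback the aldol reaction is run on the parent but-3-enoyl imide, for which α-attack is the rule, and the aryl group is attached afterwards; it sets out from 5 and returns at 11. Acylation of 5 with but-3-enoic acid (PivCl, Et3N, LiCl, THF) gives (4S)-4-benzyl-3-(but-3-enoyl)-1,3-oxazolidin-2-one F3. Its Evans syn aldol reaction with 9 (Bu2BOTf, Et3N, CH2Cl2, −78 → 0 °C) gives (4S)-4-benzyl-3-[(2S)-2-{(S)-[4-(dimethylcarbamoyloxy)-3-methoxyphenyl](hydroxy)methyl}but-3-enoyl]-1,3-oxazolidin-2-one F4. Cross-metathesis of F4 with 1-(benzyloxy)-4-ethenyl-2-methoxybenzene F5 (from 1 and Ph3P=CH2), using the second-generation Hoveyda–Grubbs catalyst (CH2Cl2, 40 °C), should give the E-styrene 11.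

Third, step 8. What may go wrong: the carbamate is reduced only under forcing conditions, under which the aluminium phenoxide can expel the benzylic ring oxygen (quinone methide formation) and hydride then removes the oxygen at C7; or the cleavage stays incomplete. In the fallback the two reductions are separated; it sets out from 17 and returns at 18. LiBH4 (THF, 0 °C → rt) reduces only the lactone and gives 4-[(2S,3R,4R)-4-{(S)-[4-(benzyloxy)-3-methoxyphenyl](hydroxy)methyl}-3-(hydroxymethyl)oxolan-2-yl]-2-methoxyphenyl dimethylcarbamate F6. The aryl carbamate is then cleaved with Cp2Zr(H)Cl (THF, rt), a reagent known to reduce aryl O-carbamates to phenols under mild, non-basic conditions, which gives 18.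

Further compounds
F1 | step 7 | methoxymethyl (2S,3S,4Z)-4-[4-(benzyloxy)-3-methoxybenzylidene]-2-[4-(dimethylcarbamoyloxy)-3-methoxyphenyl]oxolane-3-carboxylate | COc1cc(/C=C2\CO[C@H](c3ccc(OC(=O)N(C)C)c(OC)c3)[C@H]2C(=O)OCOC)ccc1OCc1ccccc1
F2 | step 7 | (2S,3S,4R)-4-{(S)-[4-(benzyloxy)-3-methoxyphenyl](hydroxy)methyl}-2-[4-(dimethylcarbamoyloxy)-3-methoxyphenyl]oxolane-3-carboxylic acid | COc1cc([C@@H](O)[C@H]2CO[C@H](c3ccc(OC(=O)N(C)C)c(OC)c3)[C@H]2C(=O)O)ccc1OCc1ccccc1
F3 | step 4 | (4S)-4-benzyl-3-(but-3-enoyl)-1,3-oxazolidin-2-one | C=CCC(=O)N1[C@@H](Cc2ccccc2)COC1=O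
F4 | step 4 | (4S)-4-benzyl-3-[(2S)-2-{(S)-[4-(dimethylcarbamoyloxy)-3-methoxyphenyl](hydroxy)methyl}but-3-enoyl]-1,3-oxazolidin-2-one | O[C@H](c1ccc(OC(=O)N(C)C)c(OC)c1)[C@H](C=C)C(=O)N1[C@@H](Cc2ccccc2)COC1=O
F5 | step 4 | 1-(benzyloxy)-4-ethenyl-2-methoxybenzene | C=Cc1ccc(OCc2ccccc2)c(OC)c1
F6 | step 8 | 4-[(2S,3R,4R)-4-{(S)-[4-(benzyloxy)-3-methoxyphenyl](hydroxy)methyl}-3-(hydroxymethyl)oxolan-2-yl]-2-methoxyphenyl dimethylcarbamate | COc1cc([C@@H](O)[C@H]2CO[C@H](c3ccc(OC(=O)N(C)C)c(OC)c3)[C@H]2CO)ccc1OCc1ccccc1
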